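Alder at 40 °C stops higher than birch at 35 °C, at 41.6 % against 36.7 % of target after 30.0 h. Yet alder's last reading still leaves 58.4 % of the starting material unconverted. Here is what stands in the flasks, and what we must say about alder.

| flask | starting material | second substrate | free enzyme | impurity | temperature | remark | time |
|---|---|---|---|---|---|---|---|
| alder | 0.020 M | 1.05 equiv | 0.02 mol% | 5.2 µM | 40 °C | the very flask that is asked about, followed so far |  |
| birch | 0.020 M | 1.05 equiv | 0.02 mol% | 5.2 µM | 35 °C | run made earlier |  |
| flask | 0.020 M | 1.05 equiv | 0.02 mol% | 5.2 µM | 40 °C |  | 30 h |

| run | time / h | target / % |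
|---|---|---|
| alder | 2.50 | 26.9 |
| alder | 8.00 | 38.6 |
| alder | 15.0 | 40.6 |
| alder | 20.0 | 41.5 |
| alder | 30.0 | 41.6 |
| birch | 2.50 | 20.3 |
| birch | 8.00 | 31.9 |
| birch | 15.0 | 36.4 |
| birch | 20.0 | 37.2 |
| birch | 30.0 | 36.7 |

(scatter of a reading: 0.3 percentage points)

- blue: at 30 h add second substrate, 100 % of the amount charged, then wait 10 h
- green: change nothing and wait 10 h more
- teal: at 30 h add free enzyme, 100 % of the amount charged, then wait 10 h
- grey: at 30 h raise the temperature by 10 K, then wait 10 h
- ochre: at 30 h take out 90 % of the target then present, then wait 10 h

1. target, in percent of the starting material first charged, at 30 h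
2. the option that brings most further target ("none" if no option brings more than 2 percentage points) (blue / green / teal / grey / ochre / none)
3. target present, with what was taken out counted in, in percent of the starting material first charged, after green
4. target present, with what was taken out counted in, in percent of the starting material first charged, after teal

- removed target is counted in
- the numbers in the tables scatter by 0.3 percentage points (one standard deviation)
- additions bring no volume worth counting

Take alder in slow motion. Over the first 2.50 h, target grows at a mean 2.15 mM h⁻¹. From 2.50 h to 8.00 h the mean is 0.425 mM h⁻¹, which is 5.06 times lower, although unconverted starting material has merely gone from 73.1 % to 61.4 %. From 15.0 h to 30.0 h the mean is 0.0133 mM h⁻¹. So we suspect the catalyst rather than the reagents. The enzyme charge is 4.00 µM and the impurity charge is larger, 5.2 µM. We carry one quantity, the surplus S, the impurity charge minus the enzyme charge, here 1.20 µM. If one impurity kills one enzyme, a positive S makes the enzyme the limiting reagent of the poisoning, and S of impurity stands over to meet later enzyme. Alder then stays near 41.6 %, and fresh enzyme is the option we expect to help. Its live part L, the added amount minus S, is 2.80 µM.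

What does L give? Replace the first stretch of the curve by its mean. Live enzyme in that stretch stood at or below the charge, so f, the mean rate per enzyme charged, sits at or below the rate per live enzyme there: 538 h⁻¹. Then L at f for 10 h makes 75.3 % of the charge, against 58.4 % unconverted. Two errors sit in this. Unconverted starting material is 58.4 % against 73.1 % at the end of that stretch, which flatters the figure. But if the fall in rate means live enzyme dropping early, f is low, and we judge this error the greater. Our reckoning takes teal close to 100 %.

The forecast gives 41.6 % now, teal as best, 41.7 % after green and 87 % after teal, reading the stall thus: “That fits enzyme being killed by the impurity in a second-order reaction”. On teal's number it stands below our reckoning.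

The simulation gives 41.8 %, with 41.8 % after green and >99.9 % after teal, so the best option is teal, bringing 58 percentage points. Grey, the strongest of the rest, brings 0.012 points.

    free enzyme → unfolded enzyme (k = 1.00 × 10⁻⁶ s⁻¹, Ea = 272 kJ mol⁻¹)
    starting material + free enzyme ⇌ first complex (K = 120 M⁻¹, k = 7600 M⁻¹ s⁻¹, Ea = 24.0 kJ mol⁻¹, ΔH = −11.0 kJ mol⁻¹)
    first complex → loaded enzyme + first product (k = 2.40 s⁻¹, Ea = 80.0 kJ mol⁻¹)
    second substrate + loaded enzyme ⇌ second complex (K = 130 M⁻¹, k = 9100 M⁻¹ s⁻¹, Ea = 28.0 kJ mol⁻¹, ΔH = −62.0 kJ mol⁻¹)
    second complex → free enzyme + target (k = 0.510 s⁻¹, Ea = 83.0 kJ mol⁻¹)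
    free enzyme + impurity → spent catalyst (k = 750 M⁻¹ s⁻¹, Ea = 42.0 kJ mol⁻¹)
    (constants at 40 °C)

The stall in alder is the loss of free enzyme to impurity: the same run without that step reaches 100 % instead of 41.8 %. At 30.0 h the impurity left is 23 % of its charge, about the surplus S of 1.20 µM, so teal's enzyme outnumbers it by about L.

A neighbour of alder charged with 1.3 × 10⁻⁶ M of impurity has a negative surplus: enzyme exceeds impurity by 2.70 µM, so about 32.5 % of the catalyst should be spent and enzyme should stay alive. The computed neighbour holds 32.5 % spent catalyst, 62.6 % free enzyme and 100 % target at 30.0 h.

Readings and results stem from a simulated flask with made-up constants.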